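## Structural features

- The target is a linear hexa-aryl pentaether: six benzene rings (A to F) joined only through diaryl ether oxygens, with fifteen free phenolic hydroxyls and no carbon–carbon bond between rings.
- Ring A is a 2,4,6-trihydroxyphenyl ether and ring F a 3,4,5-trihydroxyphenyl ether. Rings B, D and E are 3,5-dihydroxy-1,4-phenylene units whose C4 ether oxygen sits between two hydroxyls.
- Ring C alone carries five oxygens in a row: ether oxygens on the neighbouring carbons C1 (to ring B) and C2 (to ring D), hydroxyls on C3, C4 and C5, and a single hydrogen on C6.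
- There are no stereocentres and no fixed axes, so no stereochemical relationship has to be set.
- The free polyphenol (pyrogallol units on rings C and F, a phloroglucinol unit on ring A) is sensitive to air and base, so every oxygen should stay masked until the last step. The diaryl ether bonds themselves are robust.
- The real difficulty is the regiodefined oxygen pattern of ring C with its two adjacent aryl ethers, together with the hindered ether bonds at C4 of rings B, D and E.
- The key step uses exactly the C1–C5 oxygen run and the C6–H of ring C. C1 to C4 with their oxygens come from a squaric acid core, C5 (with its oxygen) and C6 from a 1-methoxyvinyl group, and the bond that closes the ring is C1–C6.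

## Logic of the disconnections

**30 from 29.** Thirteen O–CH3 bonds are cut. All hydroxyls except the two on ring B stay as methyl ethers to the end, so the oxidisable polyphenol exists only in the final flask. The forward step needs a reagent that cleaves alkyl–oxygen bonds but leaves aryl–O–aryl bonds alone, and an air-free work-up.

**29 from 27.** The two C–OH bonds at C3 and C5 of ring B are traced back to C–CHO bonds. The formyl groups are chosen because they are also what activates C4 of ring B for ether formation. The forward oxidation must proceed by aryl (not hydride) migration and must spare the electron-rich rings.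

**27 from 19 and 26.** The C4–O bond of ring B is cut. This splits the hexamer into a four-ring phenol and a two-ring electrophile. The forward SNAr needs a single free hydroxyl on 19 and a fluoride flanked by two carbonyl groups on 26.

**26 from 25, 25 from 23 and 24, 23 from 22, 22 from 20.** The ring A–O–C1(ring B) bond is cut. C1 of ring B is meta to both formyl groups and is not activated, so this bond calls for copper catalysis on a bromide. Both formyl groups must be masked as acetals at that point, otherwise the phenoxide would displace fluoride. The second formyl carbon is introduced by lithiation next to fluorine while the bromide is still in place.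

**19 from 16 (key step).** The C1–C6 bond of ring C is cut and the ring is folded back to a four-membered ring. Rechecking the atom map: the cyclobutenone carbonyl carbon becomes C1 (free OH), the aryloxy-bearing carbon C2, the methoxy-bearing carbons C3 and C4, and the vinyl carbons C5 and C6. This agrees with the target. The gain is that the whole oxygen pattern of ring C is reduced to a squarate plus a two-carbon unit. The forward step needs inward rotation of the vinyl group, a clean thermal reaction without nucleophiles that could trap the ketene, and an oxygen on C4 that is inert later. That oxygen is carried as a methyl ether, because a silyl ether there would be attacked by the fluoride released in the later SNAr step and is in any case not needed when the last step removes all methyl groups.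

**16 from 11 and 12 (through 15).** The C4–vinyl bond, the O–CH3 bond on the C4 oxygen and the C3–OCH3 bond are cut. The symmetrical diester 11 is chosen over a mixed aryl methyl ester so that the two carbonyls are equivalent and no site selectivity is needed. After addition, only the aryloxy group β to the remaining carbonyl is a vinylogous ester and can be exchanged for methoxide. The aryloxy group α to the carbonyl is therefore placed by construction. The cost is a second equivalent of 8, which is released again in the exchange. The forward step needs 1,2-addition rather than displacement of aryloxide, and alkylation of a tertiary alkoxide.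

**11 from 10 and 8, 10 from 9.** The two squarate C–O(aryl) bonds are cut back to the vinylogous acid chloride, which comes from squaric acid. The forward step needs O- rather than C-attack by an electron-rich phenol.

**8 from 7, 7 from 6 and 2, 6 from 3, 3 from 1 and 2.** The O–C1 bonds of rings E and F are cut. In each coupling the hindered partner (two ortho methoxy groups) is the phenol and the unhindered partner is the boronic acid, which is the polarity an oxidative copper coupling tolerates. The bromine of 2 survives the coupling and serves first as the site of the next boronic acid and finally as the site of the hydroxyl of 8.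

## Other disconnections considered

**Alternative 1:** The cut is at both ether bonds of ring B (ring A–O–C1 and C4–O–ring C).
- Forward step: the cationic complex A2 (divalent ruthenium on the dichloroarene) would take the phenoxide of 24 at the unhindered chloride and then the phenoxide of 19 at the chloride between the two methoxy groups. This would give A1 in one pot, followed by release of the arene from the metal and demethylation.
- In its favour: ring B arrives with its methoxy groups in place, so neither formyl groups nor a peracid are needed. Substitution on a cationic η6-arene runs under mild conditions.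
- Against it here: it needs stoichiometric ruthenium plus a complexation and a decomplexation step. The second substitution must occur at a carbon flanked by two methoxy groups, with a four-ring phenoxide, on a complex already deactivated by the first aryloxy donor. The CpRu fragment could move to another electron-rich ring. Fifteen methyl ethers remain for the end.
- Comparison: structurally it addresses only ring B and still needs 19, so it could replace steps 9 to 14 but not the key step. Mechanistically both plans are SNAr at C4 of ring B, activated by the metal there and by two formyl groups here. On step count for this junction and on avoiding peracid the alternative is the better. The chosen plan is preferred because it is metal-free and has only one leaving group, so the order of substitution cannot go wrong.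

**Alternative 2:** The cut is at C2–C3 and C5–C6 of ring A, so that ring A is built on the oxygen of a five-ring phenol.
- Forward step: the aryloxymalonate A4 and the keto diester A5 would condense twice under a methoxide base (two Claisen-type acylations) to give A3. Ester hydrolysis, decarboxylation and demethylation would follow.
- In its favour: it uses cheap three-carbon units in classical phloroglucinol chemistry, and no di-ortho-substituted phenol has to be coupled. The ring A hydroxyls arrive free, so three fewer methyl ethers have to be cleaved; on this point it is the better.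
- Against it here: ring A is the simplest ring of the molecule and its precursor 24 can be bought. The condensation would be run on a precious five-ring substrate whose α-aryloxy malonate is hindered and can lose aryloxide. Two ester groups must afterwards be removed in the presence of a free phloroglucinol. The five-ring phenol still requires ring C and the ring B–O–ring C bond.
- Comparison: structurally it solves the easy ring and leaves the hard one. Mechanistically it is strongly basic ionic chemistry, against a neutral pericyclic step. It costs at least three steps (malonate formation, condensation, ester removal) where the chosen plan spends one coupling (step 11). Both plans end with the same kind of Lewis acid demethylation, so they are equal there.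

**Alternative 3:** The cut is at ten aryl C–OH bonds (C2 and C6 of ring A; C3 and C5 of rings B, C, D and E), each traced back to C–CHO.
- Forward step: the deca-aldehyde A7 would be oxidised with a peracid and the formates cleaved with carbonate in methanol to give A6, leaving five methyl ethers to remove.
- In its favour: one operation unveils ten hydroxyls, and each pair of formyl groups also activates its ring for ether formation, so the whole chain could be assembled by one reaction type. It avoids organolithium and strained-ring chemistry. Only five methyl ethers remain, so the final deprotection is milder; on this point it is the better.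
- Against it here: ten Baeyer–Villiger events must all go by aryl migration on one molecule. Partly oxidised intermediates are free electron-rich phenols exposed to peracid. Phenoxides bearing two formyl groups are weak nucleophiles. Ring C would need a pentasubstituted fluoro-dialdehyde with an extra oxygen on C1, which is the pattern hardest to make by classical substitution.
- Comparison: the chosen plan uses the same tactic once, at ring B (steps 13 and 14), so on mechanism at that ring the two are equal. The chosen plan limits the peracid to two formyl groups and takes the ring C pattern from the squarate. On step count the alternative could be equal only if all its building blocks were at hand; each needs its own synthesis.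

Key step: step 8

Remark on the chemistry: the oxygen on C4 of the cyclobutenone (C4 of ring C) is carried as a methyl ether in place of a silyl ether, and compounds 20 and 24 are taken as purchasable.

## Route

Step 1
Reactants: 1 3,4,5-trimethoxyphenylboronic acid; 2 4-bromo-2,6-dimethoxyphenol
Product: 3 5-bromo-1,3-dimethoxy-2-(3,4,5-trimethoxyphenoxy)benzene (ring E–F bromide)
Conditions: Cu(OAc)2 (1 equiv), pyridine, 4 Å MS, CH2Cl2, dry air, rt
Reagents that add atoms: none
Why: Chan–Lam oxidative C–O coupling (transmetalation of the boronic acid to divalent copper, then C–O reductive elimination from a trivalent copper aryl phenoxide); the mild conditions tolerate the di-ortho-methoxy phenol and leave the aryl bromide untouched, and the para bromine blocks oxidative C–C dimerisation of the phenol.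

Step 2
Reactants: 3 ring E–F bromide
Product: 6 [3,5-dimethoxy-4-(3,4,5-trimethoxyphenoxy)phenyl]boronic acid, via ring E–F aryllithium 4 (not isolated), via lithium aryl(triisopropoxy)borate 5 (not isolated)
Conditions: n-BuLi, THF, −78 °C; B(OiPr)3, −78 °C to rt; 1 M HCl
Reagents that add atoms: triisopropyl borate CC(C)OB(OC(C)C)OC(C)C; water O
Why: Bromine–lithium exchange is faster than ortho-deprotonation at −78 °C; the aryllithium is trapped as the borate and hydrolysed (lithiation–borylation).

Step 3
Reactants: 6 ring E–F boronic acid; 2 4-bromo-2,6-dimethoxyphenol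
Product: 7 5-bromo-2-[3,5-dimethoxy-4-(3,4,5-trimethoxyphenoxy)phenoxy]-1,3-dimethoxybenzene (ring D–E–F bromide)
Conditions: Cu(OAc)2 (1 equiv), pyridine, 4 Å MS, CH2Cl2, dry air, rt
Reagents that add atoms: none
Why: Second Chan–Lam coupling with the same polarity as step 1 (hindered phenol, unhindered boronic acid); the cheap phenol 2 is used in excess.

Step 4
Reactants: 7 ring D–E–F bromide
Product: 8 3,5-dimethoxy-4-[3,5-dimethoxy-4-(3,4,5-trimethoxyphenoxy)phenoxy]phenol (ring D–E–F phenol; its aryl group is called the ring D–E–F aryl below)
Conditions: Pd2(dba)3 (2 mol %), tBuXPhos (8 mol %), KOH, 1,4-dioxane–H2O, 100 °C; then 1 M HCl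
Reagents that add atoms: potassium hydroxide [K+].[OH-]
Why: Palladium-catalysed hydroxylation of an unhindered aryl bromide (oxidative addition to zerovalent palladium, bromide–hydroxide exchange, C–O reductive elimination promoted by the bulky biarylphosphine); methyl and diaryl ethers are inert to hydroxide.

Step 5
Reactants: 9 squaric acid
Product: 10 3,4-dichlorocyclobut-3-ene-1,2-dione
Conditions: (COCl)2, cat. DMF, CH2Cl2, reflux
Reagents that add atoms: oxalyl chloride ClC(=O)C(Cl)=O
Why: Conversion of the vinylogous acid into the vinylogous acid chloride under chloroiminium catalysis, a standard preparation of this dichloride.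

Step 6
Reactants: 10 3,4-dichlorocyclobut-3-ene-1,2-dione; 8 ring D–E–F phenol (2 equiv)
Product: 11 3,4-bis(ring D–E–F aryloxy)cyclobut-3-ene-1,2-dione
Conditions: 8, NaH, THF, 0 °C; then 10, −78 to 0 °C
Reagents that add atoms: none
Why: Two addition–elimination substitutions at the vinylogous acid chloride carbons; the preformed sodium aryloxide at low temperature should react through oxygen rather than through the electron-rich ring carbons.

Step 7
Reactants: 11 bis(aryl) squarate; 12 methyl vinyl ether
Product: 16 racemic 2-(ring D–E–F aryloxy)-3,4-dimethoxy-4-(1-methoxyvinyl)cyclobut-2-en-1-one, via 1-methoxyvinyllithium 13 (not isolated), via lithium cyclobutenolate 14 (not isolated), via bis(aryloxy) methyl ether 15 (not isolated)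
Conditions: 12, t-BuLi, THF, −78 to 0 °C; 11, THF, −78 °C; MeOTf, −78 to −20 °C; NaOMe, MeOH, 0 °C; aq NH4Cl
Reagents that add atoms: methyl trifluoromethanesulfonate COS(=O)(=O)C(F)(F)F; sodium methoxide [Na+].[O-]C
Why: 1,2-Addition of the α-metalated enol ether to one of the two equivalent carbonyls of the squarate diester, then O-methylation of the tertiary lithium alkoxide; in 15 only the aryloxy group β to the carbonyl is a vinylogous ester, so methoxide exchanges it by conjugate addition–elimination and releases one equivalent of 8 for recovery. The C4 stereocentre forms as a racemate and disappears in step 8.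

Step 8
Reactants: 16 racemic 2-(ring D–E–F aryloxy)-3,4-dimethoxy-4-(1-methoxyvinyl)cyclobut-2-en-1-one
Product: 19 2-(ring D–E–F aryloxy)-3,4,5-trimethoxyphenol (ring C–F phenol), via dienylketene 17 (not isolated), via cyclohexa-2,4-dienone 18 (not isolated)
Conditions: toluene (0.01 M, degassed), 110 °C, argon, base-washed glassware
Reagents that add atoms: none
Why: On heating, the C1–C4 σ bond of the cyclobutenone should break in a thermal conrotatory 4π electrocyclic opening to the (Z)-dienylketene 17. The ketene carbon then bonds to the terminal CH2 of the methoxyvinyl group in a thermal disrotatory 6π electrocyclisation; this forms the C1–C6 bond and the six-membered carbocycle 18, which tautomerises to the phenol 19. The closest known reaction type is the Moore rearrangement of 4-alkenyl-4-hydroxy or 4-alkoxy cyclobutenones derived from squarates into oxygenated hydroquinones and their monoethers. No stereocentre is formed, and the one at C4 of 16 is lost. The selectivity needed is inward rotation of the vinyl group, which the outward preference of the methoxy donor on C4 should secure. The positions of the oxygens cannot change, because each ring carbon keeps its own oxygen: carbonyl carbon to C1–OH, aryloxy carbon to C2, methoxy carbons to C3 and C4, and the vinyl carbons to C5–OMe and C6–H. High dilution and the absence of protic nucleophiles and acid are meant to keep the ketene from dimerising or being trapped and the enol ether from hydrolysing.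

Step 9
Reactants: 20 2-(5-bromo-2-fluorophenyl)-1,3-dioxolane
Product: 22 5-bromo-3-(1,3-dioxolan-2-yl)-2-fluorobenzaldehyde, via aryllithium 21 (not isolated)
Conditions: LiN(iPr)2, THF, −78 °C; DMF; aq NH4Cl
Reagents that add atoms: N,N-dimethylformamide CN(C)C=O
Why: Fluorine-directed ortho-lithiation with an amide base, which does not exchange the bromide, followed by formylation; the only hydrogen ortho to fluorine is the one at the desired carbon, and the aryllithium is kept at −78 °C to prevent loss of LiF.

Step 10
Reactants: 22 5-bromo-3-(1,3-dioxolan-2-yl)-2-fluorobenzaldehyde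
Product: 23 2,2'-(5-bromo-2-fluoro-1,3-phenylene)bis(1,3-dioxolane)
Conditions: HOCH2CH2OH, cat. TsOH, toluene, reflux, azeotropic removal of water
Reagents that add atoms: ethane-1,2-diol OCCO
Why: Acid-catalysed acetalisation; with both carbonyls masked the fluoride is no longer activated and will survive the phenoxide of the next step.

Step 11
Reactants: 23 bis(dioxolane) bromide; 24 2,4,6-trimethoxyphenol
Product: 25 2,2'-[2-fluoro-5-(2,4,6-trimethoxyphenoxy)-1,3-phenylene]bis(1,3-dioxolane)
Conditions: CuI (10 mol %), picolinic acid (20 mol %), K3PO4, DMSO, 90 °C, argon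
Reagents that add atoms: none
Why: Ullmann-type C–O coupling under monovalent copper catalysis with a ligand suited to di-ortho-substituted phenols; the bromide is unhindered and the unactivated C–F bond is not touched.

Step 12
Reactants: 25 bis(dioxolane) diaryl ether
Product: 26 2-fluoro-5-(2,4,6-trimethoxyphenoxy)benzene-1,3-dicarbaldehyde
Conditions: 2 M HCl, THF, rt
Reagents that add atoms: water O
Why: Acid hydrolysis of both acetals; dilute aqueous acid at room temperature is chosen to avoid acid-promoted condensation of the aldehydes with the electron-rich ring A.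

Step 13
Reactants: 19 ring C–F phenol; 26 fluoro-dialdehyde
Product: 27 2-[2-(ring D–E–F aryloxy)-3,4,5-trimethoxyphenoxy]-5-(2,4,6-trimethoxyphenoxy)benzene-1,3-dicarbaldehyde
Conditions: K2CO3, DMF, rt to 40 °C, argon
Reagents that add atoms: none
Why: SNAr through a σ-adduct stabilised by the two ortho formyl groups, with fluoride as leaving group; 19 has a single hydroxyl and no silyl ether, so the fluoride set free can do no harm.

Step 14
Reactants: 27 hexamer dialdehyde
Product: 29 2-[2-(ring D–E–F aryloxy)-3,4,5-trimethoxyphenoxy]-5-(2,4,6-trimethoxyphenoxy)benzene-1,3-diol, via bis(formate) 28 (not isolated)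
Conditions: mCPBA, CH2Cl2, 0 °C to rt; then K2CO3, MeOH, 0 °C, argon
Reagents that add atoms: 3-chloroperoxybenzoic acid OOC(=O)c1cccc(Cl)c1
Why: Baeyer–Villiger oxidation of aryl aldehydes (Dakin-type): in the peroxy hemiacetal the aryl group, which carries an ortho aryloxy donor, should migrate in preference to hydride to give the aryl formates, which are cleaved by methanolysis.

Step 15
Reactants: 29 trideca-O-methyl hexamer diol
Product: 30 CNP0270681.0, 5-(2,4,6-trihydroxyphenoxy)-2-[2-{3,5-dihydroxy-4-[3,5-dihydroxy-4-(3,4,5-trihydroxyphenoxy)phenoxy]phenoxy}-3,4,5-trihydroxyphenoxy]benzene-1,3-diol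
Conditions: BBr3 (excess), CH2Cl2, −78 °C to rt, argon; MeOH then H2O, 0 °C
Reagents that add atoms: none
Why: Lewis acid cleavage of the thirteen aryl methyl ethers (boron coordinates the ether oxygen and bromide attacks the methyl carbon); diaryl ethers offer no carbon open to this attack and stay intact.

## Compound list

1 | 3,4,5-trimethoxyphenylboronic acid | COc1cc(B(O)O)cc(OC)c1OC | starting material
2 | 4-bromo-2,6-dimethoxyphenol | COc1cc(Br)cc(OC)c1O | starting material
3 | 5-bromo-1,3-dimethoxy-2-(3,4,5-trimethoxyphenoxy)benzene | COc1cc(Br)cc(OC)c1Oc1cc(OC)c(OC)c(OC)c1 | intermediate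
4 | [3,5-dimethoxy-4-(3,4,5-trimethoxyphenoxy)phenyl]lithium | [Li]c1cc(OC)c(Oc2cc(OC)c(OC)c(OC)c2)c(OC)c1 | intermediate (not isolated)
5 | lithium [3,5-dimethoxy-4-(3,4,5-trimethoxyphenoxy)phenyl]triisopropoxyborate | [Li+].CC(C)O[B-](OC(C)C)(OC(C)C)c1cc(OC)c(Oc2cc(OC)c(OC)c(OC)c2)c(OC)c1 | intermediate (not isolated)
6 | [3,5-dimethoxy-4-(3,4,5-trimethoxyphenoxy)phenyl]boronic acid | OB(O)c1cc(OC)c(Oc2cc(OC)c(OC)c(OC)c2)c(OC)c1 | intermediate
7 | 5-bromo-2-[3,5-dimethoxy-4-(3,4,5-trimethoxyphenoxy)phenoxy]-1,3-dimethoxybenzene | COc1cc(Br)cc(OC)c1Oc1cc(OC)c(Oc2cc(OC)c(OC)c(OC)c2)c(OC)c1 | intermediate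
8 | 3,5-dimethoxy-4-[3,5-dimethoxy-4-(3,4,5-trimethoxyphenoxy)phenoxy]phenol | Oc1cc(OC)c(Oc2cc(OC)c(Oc3cc(OC)c(OC)c(OC)c3)c(OC)c2)c(OC)c1 | intermediate
9 | squaric acid (3,4-dihydroxycyclobut-3-ene-1,2-dione) | OC1=C(O)C(=O)C1=O | starting material
10 | 3,4-dichlorocyclobut-3-ene-1,2-dione | ClC1=C(Cl)C(=O)C1=O | intermediate
11 | 3,4-bis(ring D–E–F aryloxy)cyclobut-3-ene-1,2-dione | O=C1C(=O)C(Oc2cc(OC)c(Oc3cc(OC)c(Oc4cc(OC)c(OC)c(OC)c4)c(OC)c3)c(OC)c2)=C1Oc1cc(OC)c(Oc2cc(OC)c(Oc3cc(OC)c(OC)c(OC)c3)c(OC)c2)c(OC)c1 | intermediate
12 | methyl vinyl ether | COC=C | starting material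
13 | 1-methoxyvinyllithium | [Li]C(OC)=C | intermediate (not isolated)
14 | lithium 2,3-bis(ring D–E–F aryloxy)-1-(1-methoxyvinyl)-4-oxocyclobut-2-en-1-olate (racemic) | [Li+].[O-]C1(C(OC)=C)C(=O)C(Oc2cc(OC)c(Oc3cc(OC)c(Oc4cc(OC)c(OC)c(OC)c4)c(OC)c3)c(OC)c2)=C1Oc1cc(OC)c(Oc2cc(OC)c(Oc3cc(OC)c(OC)c(OC)c3)c(OC)c2)c(OC)c1 | intermediate (not isolated)
15 | 2,3-bis(ring D–E–F aryloxy)-4-methoxy-4-(1-methoxyvinyl)cyclobut-2-en-1-one (racemic) | COC1(C(OC)=C)C(=O)C(Oc2cc(OC)c(Oc3cc(OC)c(Oc4cc(OC)c(OC)c(OC)c4)c(OC)c3)c(OC)c2)=C1Oc1cc(OC)c(Oc2cc(OC)c(Oc3cc(OC)c(OC)c(OC)c3)c(OC)c2)c(OC)c1 | intermediate (not isolated)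
16 | 2-(ring D–E–F aryloxy)-3,4-dimethoxy-4-(1-methoxyvinyl)cyclobut-2-en-1-one (racemic) | O=C1C(Oc2cc(OC)c(Oc3cc(OC)c(Oc4cc(OC)c(OC)c(OC)c4)c(OC)c3)c(OC)c2)=C(OC)C1(OC)C(OC)=C | intermediate
17 | (3Z)-2-(ring D–E–F aryloxy)-3,4,5-trimethoxyhexa-1,3,5-trien-1-one | O=C=C(Oc1cc(OC)c(Oc2cc(OC)c(Oc3cc(OC)c(OC)c(OC)c3)c(OC)c2)c(OC)c1)/C(OC)=C(/OC)C(OC)=C | intermediate (not isolated)
18 | 2-(ring D–E–F aryloxy)-3,4,5-trimethoxycyclohexa-2,4-dien-1-one | O=C1CC(OC)=C(OC)C(OC)=C1Oc1cc(OC)c(Oc2cc(OC)c(Oc3cc(OC)c(OC)c(OC)c3)c(OC)c2)c(OC)c1 | intermediate (not isolated)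
19 | 2-(ring D–E–F aryloxy)-3,4,5-trimethoxyphenol | Oc1cc(OC)c(OC)c(OC)c1Oc1cc(OC)c(Oc2cc(OC)c(Oc3cc(OC)c(OC)c(OC)c3)c(OC)c2)c(OC)c1 | intermediate
20 | 2-(5-bromo-2-fluorophenyl)-1,3-dioxolane | Fc1ccc(Br)cc1C1OCCO1 | starting material
21 | [5-bromo-3-(1,3-dioxolan-2-yl)-2-fluorophenyl]lithium | [Li]c1cc(Br)cc(C2OCCO2)c1F | intermediate (not isolated)
22 | 5-bromo-3-(1,3-dioxolan-2-yl)-2-fluorobenzaldehyde | O=Cc1cc(Br)cc(C2OCCO2)c1F | intermediate
23 | 2,2'-(5-bromo-2-fluoro-1,3-phenylene)bis(1,3-dioxolane) | Fc1c(C2OCCO2)cc(Br)cc1C1OCCO1 | intermediate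
24 | 2,4,6-trimethoxyphenol | COc1cc(OC)c(O)c(OC)c1 | starting material
25 | 2,2'-[2-fluoro-5-(2,4,6-trimethoxyphenoxy)-1,3-phenylene]bis(1,3-dioxolane) | Fc1c(C2OCCO2)cc(Oc2c(OC)cc(OC)cc2OC)cc1C1OCCO1 | intermediate
26 | 2-fluoro-5-(2,4,6-trimethoxyphenoxy)benzene-1,3-dicarbaldehyde | O=Cc1cc(Oc2c(OC)cc(OC)cc2OC)cc(C=O)c1F | intermediate
27 | 2-[2-(ring D–E–F aryloxy)-3,4,5-trimethoxyphenoxy]-5-(2,4,6-trimethoxyphenoxy)benzene-1,3-dicarbaldehyde | O=Cc1cc(Oc2c(OC)cc(OC)cc2OC)cc(C=O)c1Oc1cc(OC)c(OC)c(OC)c1Oc1cc(OC)c(Oc2cc(OC)c(Oc3cc(OC)c(OC)c(OC)c3)c(OC)c2)c(OC)c1 | intermediate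
28 | 2-[2-(ring D–E–F aryloxy)-3,4,5-trimethoxyphenoxy]-5-(2,4,6-trimethoxyphenoxy)-1,3-phenylene diformate | O=COc1cc(Oc2c(OC)cc(OC)cc2OC)cc(OC=O)c1Oc1cc(OC)c(OC)c(OC)c1Oc1cc(OC)c(Oc2cc(OC)c(Oc3cc(OC)c(OC)c(OC)c3)c(OC)c2)c(OC)c1 | intermediate (not isolated)
29 | 2-[2-(ring D–E–F aryloxy)-3,4,5-trimethoxyphenoxy]-5-(2,4,6-trimethoxyphenoxy)benzene-1,3-diol | Oc1cc(Oc2c(OC)cc(OC)cc2OC)cc(O)c1Oc1cc(OC)c(OC)c(OC)c1Oc1cc(OC)c(Oc2cc(OC)c(Oc3cc(OC)c(OC)c(OC)c3)c(OC)c2)c(OC)c1 | intermediate
30 | CNP0270681.0, 5-(2,4,6-trihydroxyphenoxy)-2-[2-{3,5-dihydroxy-4-[3,5-dihydroxy-4-(3,4,5-trihydroxyphenoxy)phenoxy]phenoxy}-3,4,5-trihydroxyphenoxy]benzene-1,3-diol | Oc1cc(O)c(Oc2cc(O)c(Oc3cc(O)c(O)c(O)c3Oc3cc(O)c(Oc4cc(O)c(Oc5cc(O)c(O)c(O)c5)c(O)c4)c(O)c3)c(O)c2)c(O)c1 | target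

## Step count and least certain steps

Total: 15 steps. Longest linear sequence: 10 steps (steps 1, 2, 3, 4, 6, 7, 8, 13, 14, 15).

**Key step (step 8).** The most likely failure is diversion of the dienylketene before it cyclises: dimerisation, capture by traces of water or methanol, or acid-catalysed hydrolysis of the enol ether before ring opening. A ketene carbon carrying so large an aryloxy group has not been tried in this reaction type.
The fallback sets out from 8 and leaves the squarate chemistry. Copper-catalysed coupling of 8 with 2-bromo-3,4,5-trimethoxybenzaldehyde (COc1cc(C=O)c(Br)c(OC)c1OC; CuI, picolinic acid, K3PO4, DMSO, 90 °C) should give 2-(ring D–E–F aryloxy)-3,4,5-trimethoxybenzaldehyde F1, helped by the ortho formyl group. Baeyer–Villiger oxidation with mCPBA should give the aryl formate 2-(ring D–E–F aryloxy)-3,4,5-trimethoxyphenyl formate F2, and methanolysis with K2CO3 in MeOH then returns to the route at 19. This classical sequence is shorter than steps 5 to 8; it is kept as the fallback because the plan is built around the squarate-based ring synthesis.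

**Step 7.** What may go wrong is attack of the organolithium at an aryloxy-bearing carbon of the activated diaryl ester, with loss of aryloxide and a second addition, or incomplete methylation of the hindered tertiary alkoxide.
The fallback sets out from 10 and 8 and uses a less activated mixed ester. Compound 10 with one equivalent of methanol should give 3-chloro-4-methoxycyclobut-3-ene-1,2-dione F3. The sodium salt of 8 then displaces the chloride to give 3-(ring D–E–F aryloxy)-4-methoxycyclobut-3-ene-1,2-dione F4. Addition of 13 at −78 °C is expected at the carbonyl vinylogous to the weaker aryloxy donor, which is also the one next to the small methoxy group, and gives the lithium alkoxide lithium 3-(ring D–E–F aryloxy)-2-methoxy-1-(1-methoxyvinyl)-4-oxocyclobut-2-en-1-olate F5. Methylation with MeOTf returns to the route at 16. This path saves one equivalent of 8 but depends on site selectivity between two different carbonyls.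

**Step 14.** What may go wrong is hydride instead of aryl migration at one of the two formyl groups (giving a carboxylic acid), or oxidation of the electron-rich rings, above all ring A, by the peracid.
The fallback sets out from 19 and 24 and avoids formyl groups altogether. Copper-catalysed coupling of 24 with the known 2,5-dibromo-1,3-dimethoxybenzene (COc1cc(Br)cc(OC)c1Br) at its unhindered bromide should give 2-bromo-1,3-dimethoxy-5-(2,4,6-trimethoxyphenoxy)benzene F6. A second, hindered coupling of F6 with 19 (CuI, 2,2,6,6-tetramethylheptane-3,5-dione, Cs2CO3, NMP, 120 °C, or a palladium catalyst with a bulky biarylphosphine) should give the pentadeca-O-methyl ether of the target F7. Demethylation with BBr3 as in step 15 comes back to the route at 30.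

**Step 15.** What may go wrong is incomplete cleavage of some of the thirteen methyl ethers, because boron chelates build up on the neighbouring oxygens, and oxidative degradation of the free polyphenol during isolation.
The fallback sets out from 29. After treatment with BBr3 the crude product is acetylated in the same flask (Ac2O, pyridine) to the pentadeca-acetate of the target F8, which is stable to air and can be purified by chromatography; partly methylated material is separated at this stage. Acid methanolysis (HCl in MeOH, argon) then returns to the route at 30.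

## Further compounds

F1 | step 8 | 2-(ring D–E–F aryloxy)-3,4,5-trimethoxybenzaldehyde | O=Cc1cc(OC)c(OC)c(OC)c1Oc1cc(OC)c(Oc2cc(OC)c(Oc3cc(OC)c(OC)c(OC)c3)c(OC)c2)c(OC)c1
F2 | step 8 | 2-(ring D–E–F aryloxy)-3,4,5-trimethoxyphenyl formate | O=COc1cc(OC)c(OC)c(OC)c1Oc1cc(OC)c(Oc2cc(OC)c(Oc3cc(OC)c(OC)c(OC)c3)c(OC)c2)c(OC)c1
F3 | step 7 | 3-chloro-4-methoxycyclobut-3-ene-1,2-dione | COC1=C(Cl)C(=O)C1=O
F4 | step 7 | 3-(ring D–E–F aryloxy)-4-methoxycyclobut-3-ene-1,2-dione | COC1=C(Oc2cc(OC)c(Oc3cc(OC)c(Oc4cc(OC)c(OC)c(OC)c4)c(OC)c3)c(OC)c2)C(=O)C1=O
F5 | step 7 | lithium 3-(ring D–E–F aryloxy)-2-methoxy-1-(1-methoxyvinyl)-4-oxocyclobut-2-en-1-olate (racemic) | [Li+].[O-]C1(C(OC)=C)C(OC)=C(Oc2cc(OC)c(Oc3cc(OC)c(Oc4cc(OC)c(OC)c(OC)c4)c(OC)c3)c(OC)c2)C1=O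
F6 | step 14 | 2-bromo-1,3-dimethoxy-5-(2,4,6-trimethoxyphenoxy)benzene | COc1cc(Oc2c(OC)cc(OC)cc2OC)cc(OC)c1Br
F7 | step 14 | pentadeca-O-methyl ether of the target | COc1cc(OC)c(Oc2cc(OC)c(Oc3cc(OC)c(OC)c(OC)c3Oc3cc(OC)c(Oc4cc(OC)c(Oc5cc(OC)c(OC)c(OC)c5)c(OC)c4)c(OC)c3)c(OC)c2)c(OC)c1
F8 | step 15 | pentadeca-acetate of the target | CC(=O)Oc1cc(OC(C)=O)c(Oc2cc(OC(C)=O)c(Oc3cc(OC(C)=O)c(OC(C)=O)c(OC(C)=O)c3Oc3cc(OC(C)=O)c(Oc4cc(OC(C)=O)c(Oc5cc(OC(C)=O)c(OC(C)=O)c(OC(C)=O)c5)c(OC(C)=O)c4)c(OC(C)=O)c3)c(OC(C)=O)c2)c(OC(C)=O)c1
A1 | alternative 1 | CpRu hexafluorophosphate complex (divalent ruthenium on ring B) of the pentadeca-O-methyl ether of the target | COc1cc(OC)c(Oc2cc(OC)c(Oc3cc(OC)c(OC)c(OC)c3Oc3cc(OC)c(Oc4cc(OC)c(Oc5cc(OC)c(OC)c(OC)c5)c(OC)c4)c(OC)c3)c(OC)c2)c(OC)c1.[cH-]1cccc1.[Ru+2].F[P-](F)(F)(F)(F)F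
A2 | alternative 1 | [CpRu(η6-2,5-dichloro-1,3-dimethoxybenzene)]PF6 (divalent ruthenium) | COc1cc(Cl)cc(OC)c1Cl.[cH-]1cccc1.[Ru+2].F[P-](F)(F)(F)(F)F
A3 | alternative 2 | dodeca-O-methyl hexamer with free ring A hydroxyls and methyl esters at C3 and C5 of ring A | COC(=O)c1c(O)c(C(=O)OC)c(O)c(Oc2cc(OC)c(Oc3cc(OC)c(OC)c(OC)c3Oc3cc(OC)c(Oc4cc(OC)c(Oc5cc(OC)c(OC)c(OC)c5)c(OC)c4)c(OC)c3)c(OC)c2)c1O
A4 | alternative 2 | diethyl aryloxymalonate of the ring B–F pentamer | CCOC(=O)C(C(=O)OCC)Oc1cc(OC)c(Oc2cc(OC)c(OC)c(OC)c2Oc2cc(OC)c(Oc3cc(OC)c(Oc4cc(OC)c(OC)c(OC)c4)c(OC)c3)c(OC)c2)c(OC)c1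
A5 | alternative 2 | dimethyl 3-oxopentanedioate | COC(=O)CC(=O)CC(=O)OC
A6 | alternative 3 | decahydroxy penta-O-methyl hexamer (methyl ethers at C4 of rings A and C and on ring F) | COc1cc(O)c(Oc2cc(O)c(Oc3cc(O)c(OC)c(O)c3Oc3cc(O)c(Oc4cc(O)c(Oc5cc(OC)c(OC)c(OC)c5)c(O)c4)c(O)c3)c(O)c2)c(O)c1
A7 | alternative 3 | deca-aldehyde (formyl at C2 and C6 of ring A and at C3 and C5 of rings B, C, D and E) | COc1cc(C=O)c(Oc2cc(C=O)c(Oc3cc(C=O)c(OC)c(C=O)c3Oc3cc(C=O)c(Oc4cc(C=O)c(Oc5cc(OC)c(OC)c(OC)c5)c(C=O)c4)c(C=O)c3)c(C=O)c2)c(C=O)c1
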